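**Retrosynthetic overview**
1. Target 16 ⇐ acetylation and angeloylation (C–O) of 7β,13-diol 14, whose C7 carbinol comes from C13-OH-directed reduction of 7-ketone 13; both angelates come from one batch of mixed anhydride 11, made from angelic acid 10.
2. 13 ⇐ dienedione 7: the C9–O bond from catalyst-controlled conjugate borylation/oxidation of the cycloheptenone.
3. 7 ⇐ dienedione 6: the C13–O bond (the key bond, which also sets C6) from a new palladium-catalysed methyl C–H acetoxylation steered by a chiral transient directing group.
4. 6 ⇐ SeO2 allylic oxidation of Δ8-alkene 4 ⇐ C8–H bromination/elimination of vulgarone B 2 ⇐ allylic oxidation of (+)-α-longipinene 1.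
5. Rings: none is built; the cyclobutane, cyclohexene and cycloheptane rings and the C4, C5, C10, C11 stereocentres come intact from 1, and only C–H and C–O bonds change.

Assumption: commercial (+)-α-longipinene is the (1R,2S,7R,8R) enantiomer, which has the C4, C5, C10, C11 configuration of the target (natural Stevia longipinene series).

Numbering used (longipinane): C1(=O)–C2=C3(C12)–C4; cyclobutane C4–C5–C11–C10; C5–C6(C13,C14)–C7–C8–C9–C10(C15); C11–C1. α is the face of the seven-membered ring that carries H5, H11 and the C15 methyl (C13 is the α substituent of C6); β is the face bridged by C4. The target is (4R,5S,6S,7R,9R,10R,11R)-7β-acetoxy-9α,13-bis(angeloyloxy)longipin-2-en-1-one.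

**Step 1**
Reactants: 1 (+)-α-longipinene
Product: 2 longipin-2-en-1-one (vulgarone B)
Conditions: CrO3, 3,5-dimethylpyrazole, CH2Cl2, −20 °C
Reagents that add atoms: chromium trioxide, O=[Cr](=O)=O
Why: Allylic oxidation by hexavalent chromium takes the only ring allylic CH2 (C1) of the trisubstituted alkene to the enone, as in α-pinene to verbenone; no stereocentre is formed, and the enone shields the C1–C4 part from later electrophilic oxidants.

**Step 2**
Reactants: 2 longipin-2-en-1-one
Product: 3 8-bromolongipin-2-en-1-one (C8 epimers)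
Conditions: N-bromo-N-tert-butyl-3,5-bis(trifluoromethyl)benzamide (1.1 equiv), PhCF3, blue LEDs, rt
Reagents that add atoms: N-bromo-N-tert-butyl-3,5-bis(trifluoromethyl)benzamide, CC(C)(C)N(Br)C(=O)c1cc(cc(c1)C(F)(F)F)C(F)(F)F
Why: Amidyl-radical C–H bromination is a radical chain in which the bulky electrophilic amidyl radical abstracts hydrogen from the most accessible and electron-rich methylene; that is C8, the only CH2 without a quaternary neighbour and the one farthest from the enone, and its configuration is irrelevant.

**Step 3**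
Reactants: 3 8-bromolongipin-2-en-1-one
Product: 4 longipina-2,8-dien-1-one
Conditions: DBU, toluene, 90 °C
Reagents that add atoms: none
Why: E2 dehydrobromination is expected to remove the less shielded C9–H (next to the tied-back cyclobutane carbon C10, not the gem-dimethyl carbon C6) to give the C8=C9 alkene; any Δ7 isomer is separated after step 4, where it gives a different alcohol.

**Step 4**
Reactants: 4 longipina-2,8-dien-1-one
Product: 5 7-hydroxylongipina-2,8-dien-1-one (C7 epimers)
Conditions: SeO2 (0.3 equiv), tBuOOH (3 equiv), CH2Cl2, rt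
Reagents that add atoms: tert-butyl hydroperoxide, CC(C)(C)OO; selenium dioxide, O=[Se]=O
Why: Catalytic SeO2 allylic oxidation (ene reaction then [2,3]-sigmatropic shift) is regiospecific here because only C7 carries allylic hydrogens, so oxygen lands on C7 and the alkene returns to C8=C9; the electron-poor enone alkene does not react, and both C7 epimers (and any enone 6 already formed) are carried on.

**Step 5**
Reactants: 5 7-hydroxylongipina-2,8-dien-1-one
Product: 6 longipina-2,8-diene-1,7-dione
Conditions: Dess–Martin periodinane, CH2Cl2, rt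
Reagents that add atoms: none
Why: Dess–Martin oxidation of the secondary allylic alcohol gives the C7 enone and erases the uncontrolled C7 centre.

**Step 6**
Reactants: 6 longipina-2,8-diene-1,7-dione
Product: 7 13-acetoxylongipina-2,8-diene-1,7-dione (acetoxymethyl on the α face of C6)
Conditions: Pd(OAc)2 (10 mol %), tert-leucine (40 mol %, one enantiomer), 1-fluoro-2,4,6-trimethylpyridinium tetrafluoroborate (1.5 equiv), AcOH/HFIP 1:4, 70 °C
Reagents that add atoms: acetic acid, CC(O)=O
Why: Proposed new method: diastereotopic-methyl-selective β-C(sp3)–H acetoxylation of an α-quaternary ketone under chiral transient-directing-group control. tert-Leucine condenses reversibly with the C7 ketone, and its imine nitrogen and carboxylate hold divalent palladium syn to C6, so that concerted metalation–deprotonation of one C6 methyl closes a five-membered palladacycle. The ketone has no α-hydrogen and its other β-carbon (C9) is sp2, so the two C6 methyls are the only C–H bonds within reach. Because the dienone is nearly flat and locally symmetric, the tert-butyl group of the auxiliary decides which methyl is cleaved (C13, α), and this sets C6; the amino-acid enantiomer is the one that selects C13, both being sold. The bystanding F+ oxidant raises the palladacycle to tetravalent palladium, and acetate then forms the C13–O bond by C–O reductive elimination at the primary carbon (SN2-type). The closest known reactions are transient-directing-group β-C–H arylation of ketones, amino-acid-controlled benzylic C(sp3)–H acyloxylation/fluorination of 2-alkylbenzaldehydes with the same oxidant, and oxime-directed acetoxylation of tert-butyl-type methyls.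

**Step 7**
Reactants: 7 13-acetoxylongipina-2,8-diene-1,7-dione
Product: 9 13-acetoxy-9α-hydroxylongipin-2-ene-1,7-dione, via β-boryl ketone 8 (not isolated)
Conditions: B2pin2 (1.1 equiv), Cu(MeCN)4PF6 (5 mol %), (R,R)-QuinoxP* (6 mol %), LiOtBu (10 mol %), MeOH (2 equiv), THF, 0 °C to rt; then NaBO3·4H2O, THF/H2O, rt
Reagents that add atoms: bis(pinacolato)diboron, CC1(C)OB(OC1(C)C)B2OC(C)(C)C(C)(C)O2; sodium perborate (NaBO3), [Na+].[O-]OB=O
Why: Asymmetric conjugate borylation by a chiral boryl complex of monovalent copper adds boron to C9 of the β-monosubstituted cycloheptenone much faster than to the β,β-disubstituted C1 enone; the ligand delivers it to the α face (catalyst control, since the substrate bias is expected to be small; the ligand enantiomer is matched in a test run), and perborate oxidation converts C–B into C–O with retention.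

**Step 8**
Reactants: 10 angelic acid
Product: 11 angelic 2,4,6-trichlorobenzoic anhydride
Conditions: 2,4,6-Cl3C6H2COCl (1.0 equiv), Et3N (1.05 equiv), toluene, 0 °C to rt; filter, concentrate; one batch (about 3.5 equiv relative to 9) is stored cold under argon for steps 9 and 12
Reagents that add atoms: 2,4,6-trichlorobenzoyl chloride, O=C(Cl)c1c(Cl)cc(Cl)cc1Cl
Why: Acyl substitution of the acid chloride by triethylammonium angelate gives the Yamaguchi mixed anhydride; without DMAP or heat the Z alkene is not isomerised, and no stereocentre is involved.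

**Step 9**
Reactants: 9 13-acetoxy-9α-hydroxylongipin-2-ene-1,7-dione; 11 angelic 2,4,6-trichlorobenzoic anhydride
Product: 12 13-acetoxy-9α-angeloyloxylongipin-2-ene-1,7-dione
Conditions: 11 (2 equiv), 2,6-lutidine (2.5 equiv), toluene, 80 °C (no DMAP)
Reagents that add atoms: none
Why: Yamaguchi-type mixed-anhydride esterification, in which the alcohol attacks the unhindered angeloyl carbonyl of 11, is the standard way to put an angelate on a hindered secondary alcohol without Z-to-E isomerisation; the weak, non-nucleophilic base and the absence of DMAP limit β-elimination of the new ester from the C7 ketone, and C9 keeps its configuration because only the O–H bond reacts.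

**Step 10**
Reactants: 12 13-acetoxy-9α-angeloyloxylongipin-2-ene-1,7-dione
Product: 13 9α-angeloyloxy-13-hydroxylongipin-2-ene-1,7-dione
Conditions: [tBu2Sn(OH)Cl]2 (5 mol %), MeOH/THF 1:1, 30 °C
Reagents that add atoms: none
Why: Distannoxane-catalysed transesterification is neutral and cleaves the primary acetate in preference to the hindered, conjugated secondary angelate, so the β-acyloxy ketone is never exposed to base.

**Step 11**
Reactants: 13 9α-angeloyloxy-13-hydroxylongipin-2-ene-1,7-dione
Product: 14 9α-angeloyloxy-7β,13-dihydroxylongipin-2-en-1-one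
Conditions: Me4NBH(OAc)3, MeCN/AcOH 1:1, −25 °C
Reagents that add atoms: none
Why: In this Evans–Saksena hydroxyl-directed reduction the borohydride binds O13 and delivers hydride to C7 through a six-membered transition state from the α face, giving the 7β alcohol trans to the CH2OH; the C1 enone and the ester have no directing hydroxyl and are untouched.

**Step 12**
Reactants: 14 9α-angeloyloxy-7β,13-dihydroxylongipin-2-en-1-one; 11 angelic 2,4,6-trichlorobenzoic anhydride
Product: 15 9α,13-bis(angeloyloxy)-7β-hydroxylongipin-2-en-1-one
Conditions: 11 (1.2 equiv), 2,6-lutidine (2 equiv), toluene, 50 °C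
Reagents that add atoms: none
Why: The same mixed-anhydride esterification under milder conditions acylates the primary C13 hydroxyl far faster than the secondary C7 hydroxyl, which sits next to the quaternary C6.

**Step 13**
Reactants: 15 9α,13-bis(angeloyloxy)-7β-hydroxylongipin-2-en-1-one
Product: 16 7β-acetoxy-9α,13-bis(angeloyloxy)longipin-2-en-1-one
Conditions: Ac2O, DMAP (cat.), pyridine, rt
Reagents that add atoms: acetic anhydride, CC(=O)OC(C)=O
Why: DMAP-catalysed acetylation of the last free, hindered secondary alcohol; formed alkyl angelates are stable to these conditions.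

**Compound list**
1 | (+)-α-longipinene, (1R,2S,7R,8R)-2,6,6,9-tetramethyltricyclo[5.4.0.0(2,8)]undec-9-ene | CC1(C)[C@@H]2[C@H]3CC=C(C)[C@@H]2[C@@]3(C)CCC1 | starting material
2 | longipin-2-en-1-one (vulgarone B), core as in 1 | CC1(C)[C@@H]2[C@H]3C(=O)C=C(C)[C@@H]2[C@@]3(C)CCC1 | intermediate
3 | 8-bromolongipin-2-en-1-one, both C8 epimers | CC1(C)[C@@H]2[C@H]3C(=O)C=C(C)[C@@H]2[C@@]3(C)CC(Br)C1 | intermediate
4 | longipina-2,8-dien-1-one | CC1(C)[C@@H]2[C@H]3C(=O)C=C(C)[C@@H]2[C@@]3(C)C=CC1 | intermediate
5 | 7-hydroxylongipina-2,8-dien-1-one, both C7 epimers | CC1(C)[C@@H]2[C@H]3C(=O)C=C(C)[C@@H]2[C@@]3(C)C=CC1O | intermediate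
6 | longipina-2,8-diene-1,7-dione | CC1(C)[C@@H]2[C@H]3C(=O)C=C(C)[C@@H]2[C@@]3(C)C=CC1=O | intermediate
7 | 13-acetoxylongipina-2,8-diene-1,7-dione, CH2OAc on the α face of C6 | CC(=O)OC[C@]1(C)[C@@H]2[C@H]3C(=O)C=C(C)[C@@H]2[C@@]3(C)C=CC1=O | intermediate
8 | 13-acetoxy-9α-(4,4,5,5-tetramethyl-1,3,2-dioxaborolan-2-yl)longipin-2-ene-1,7-dione | CC(=O)OC[C@]1(C)[C@@H]2[C@H]3C(=O)C=C(C)[C@@H]2[C@@]3(C)[C@H](B4OC(C)(C)C(C)(C)O4)CC1=O | intermediate
9 | 13-acetoxy-9α-hydroxylongipin-2-ene-1,7-dione | CC(=O)OC[C@]1(C)[C@@H]2[C@H]3C(=O)C=C(C)[C@@H]2[C@@]3(C)[C@H](O)CC1=O | intermediate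
10 | angelic acid, (Z)-2-methylbut-2-enoic acid | C/C=C(/C)C(=O)O | starting material
11 | angelic 2,4,6-trichlorobenzoic anhydride, (Z)-2-methylbut-2-enoic 2,4,6-trichlorobenzoic anhydride | C/C=C(/C)C(=O)OC(=O)c1c(Cl)cc(Cl)cc1Cl | intermediate
12 | 13-acetoxy-9α-angeloyloxylongipin-2-ene-1,7-dione | CC(=O)OC[C@]1(C)[C@@H]2[C@H]3C(=O)C=C(C)[C@@H]2[C@@]3(C)[C@H](OC(=O)/C(C)=C\C)CC1=O | intermediate
13 | 9α-angeloyloxy-13-hydroxylongipin-2-ene-1,7-dione | OC[C@]1(C)[C@@H]2[C@H]3C(=O)C=C(C)[C@@H]2[C@@]3(C)[C@H](OC(=O)/C(C)=C\C)CC1=O | intermediate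
14 | 9α-angeloyloxy-7β,13-dihydroxylongipin-2-en-1-one | OC[C@]1(C)[C@@H]2[C@H]3C(=O)C=C(C)[C@@H]2[C@@]3(C)[C@H](OC(=O)/C(C)=C\C)C[C@H]1O | intermediate
15 | 9α,13-bis(angeloyloxy)-7β-hydroxylongipin-2-en-1-one | C/C=C(/C)C(=O)OC[C@]1(C)[C@@H]2[C@H]3C(=O)C=C(C)[C@@H]2[C@@]3(C)[C@H](OC(=O)/C(C)=C\C)C[C@H]1O | intermediate
16 | (4R,5S,6S,7R,9R,10R,11R)-7β-acetoxy-9α,13-bis(angeloyloxy)longipin-2-en-1-one | C/C=C(/C)C(=O)OC[C@]1(C)[C@@H]2[C@H]3C(=O)C=C(C)[C@@H]2[C@@]3(C)[C@H](OC(=O)/C(C)=C\C)C[C@H]1OC(C)=O | target

**Step count**
Total steps: 13 (12 on the main line plus the one-step preparation of reagent 11). Longest linear sequence: 12 (1 to 16 through steps 1–7 and 9–13).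

**Three steps most likely to fail**

Risk at step 2 (site selectivity among C7, C8, C9 and tolerance of the enone in a radical chain). The fallback sets out from 2 and comes back at 4, replacing the radical bromination by metal-oxo C–H oxidation and the E2 step by enol triflate reduction. Fe(PDP)(MeCN)2(SbF6)2 with H2O2 and AcOH in MeCN oxidises the same C8 methylene to longipin-2-ene-1,8-dione F1. KN(SiMe3)2 and PhNTf2 at −78 °C give the kinetic enol triflate 1-oxolongipina-2,8-dien-8-yl trifluoromethanesulfonate F2. Pd(OAc)2/PPh3 with HCO2H and Bu3N in DMF at 60 °C reduces it to 4.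

Risk at step 3 (regiochemistry of the elimination; the preference for C9–H over C7–H is a steric argument only). The fallback sets out from 3 and comes back at 6, using the other regioisomer instead of discarding it. If the DBU elimination of 3 gives mainly longipina-2,7-dien-1-one F3, singlet oxygen (O2, tetraphenylporphyrin, visible light, CH2Cl2) undergoes the ene reaction with oxygen adding at C7 and the double bond moving to C8=C9, since C9 holds the only allylic hydrogens. This gives 7-hydroperoxylongipina-2,8-dien-1-one F4, which Ac2O, pyridine and DMAP dehydrate in the same flask to 6; steps 4 and 5 are then skipped.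

Risk at step 6 (the new C–H acetoxylation; imine formation at the hindered enone, methyl selection and the C–O forming elimination are all untested here). The fallback uses known oxime-directed chemistry, sets out from 6 and comes back at 7. Compound 6 is converted with NH2OH·HCl and NaOAc in EtOH at 60 °C into longipina-2,8-diene-1,7-dione dioxime F5. Treatment with Pd(OAc)2 (10 mol %) and PhI(OAc)2 in AcOH/Ac2O at 90 °C acetylates both oxime hydroxyls in the flask and acetoxylates a C6 methyl through the C7 O-acetyl oxime. The C1 oxime has only a cyclobutane methine within reach, which does not palladate. This gives 13-acetoxylongipina-2,8-diene-1,7-dione bis(O-acetyloxime) F6 after chromatographic removal of its C6 epimer, since this version has no stereocontrol. Aqueous NaHSO3 in EtOH at 80 °C then cleaves both oxime esters to give 7.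

**Further compounds**
F1 | step 2 | longipin-2-ene-1,8-dione | CC1(C)[C@@H]2[C@H]3C(=O)C=C(C)[C@@H]2[C@@]3(C)CC(=O)C1
F2 | step 2 | 1-oxolongipina-2,8-dien-8-yl trifluoromethanesulfonate | CC1(C)[C@@H]2[C@H]3C(=O)C=C(C)[C@@H]2[C@@]3(C)C=C(OS(=O)(=O)C(F)(F)F)C1
F3 | step 3 | longipina-2,7-dien-1-one | CC1(C)[C@@H]2[C@H]3C(=O)C=C(C)[C@@H]2[C@@]3(C)CC=C1
F4 | step 3 | 7-hydroperoxylongipina-2,8-dien-1-one (C7 epimers) | CC1(C)[C@@H]2[C@H]3C(=O)C=C(C)[C@@H]2[C@@]3(C)C=CC1OO
F5 | step 6 | longipina-2,8-diene-1,7-dione dioxime | CC1(C)[C@@H]2[C@H]3C(=NO)C=C(C)[C@@H]2[C@@]3(C)C=CC1=NO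
F6 | step 6 | 13-acetoxylongipina-2,8-diene-1,7-dione bis(O-acetyloxime) | CC(=O)OC[C@]1(C)[C@@H]2[C@H]3C(=NOC(C)=O)C=C(C)[C@@H]2[C@@]3(C)C=CC1=NOC(C)=O
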